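**Plan**

- Retrosynthetic cuts, in order: the glycerol chain at C7″–C8″ (aldol) and at the aryl O–CH2 bond (etherification); the C9–O bond of the second tetrahydrofuran ring (back to a γ-lactone); the O–C7′ bond (removal of the lactone ring oxygen); the cyclobutanone bonds C9–C8 and C7′–C8′ (ketene plus alkene); the aryl–C7 bond (aryl triflate plus 2,3-dihydrofuran).
- Enabling feature: the second tetrahydrofuran ring is C8–C9H2–O–C7′H(aryl)–C8′. Without its oxygen these four carbons form a four-membered ketone (carbonyl at C9) cis-fused through C8–C8′ to the first ring C7–O–C9′–C8′–C8, so one oxygen inserted between C9 and C7′ of that strained ketone restores the furofuran skeleton at the lactone level.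
- Forward order: the first tetrahydrofuran ring is 2,3-dihydrofuran, arylated at C7; the cyclobutanone is added across C8=C8′; oxygen insertion gives the γ-lactone; reduction and C9–O closure give the second tetrahydrofuran ring; the chain is joined last by O-alkylation and aldol addition.
- Stereochemistry: C7 from the chiral ligand of the Heck arylation; C8 and C8′ from cycloaddition anti to the C7 aryl group; C7′ (aryl endo) from hydrogen delivery to the convex face of the cyclobutanone, kept by the retentive 1,2-shift; C7″ and C8″ from the (S)-benzyloxazolidinone in a syn aldol reaction.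

Key step: step 7

Remarks. Atom labels C7–C9, C7′–C9′ (furofuran) and C7″–C9″ (glycerol chain) are lignan locants; locants inside compound names are systematic. TBS = tert-butyldimethylsilyl; endo = on the concave face of the bicycle. ArO– = aryloxy residue of phenol 19. The plain arylketene is not used, because a monosubstituted ketene would oligomerise faster than it adds to an unactivated alkene; an α-chlorine activates the ketene and is removed in step 6.
Assumption: the (S)-configured phosphinooxazoline is taken to give the (2R)-dihydrofuran, the sense known for phenyl triflate; if the sense were reversed, the (R)-ligand would be used.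

**Step 1**
Reactants: 1 4-(benzyloxy)-3-methoxyphenol
Product: 2 4-(benzyloxy)-3-methoxyphenyl trifluoromethanesulfonate
Conditions: Tf2O, pyridine, CH2Cl2, 0 °C
Reagents that add atoms: trifluoromethanesulfonic anhydride, O=S(=O)(OS(=O)(=O)C(F)(F)F)C(F)(F)F
Why: O-Sulfonylation (triflation) of a phenol is routine and turns the phenolic C–O bond into a leaving group for oxidative addition; no stereocentre is involved.

**Step 2**
Reactants: 2 4-(benzyloxy)-3-methoxyphenyl trifluoromethanesulfonate; 3 2,3-dihydrofuran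
Product: 4 (2R)-2-[4-(benzyloxy)-3-methoxyphenyl]-2,5-dihydrofuran
Conditions: Pd2(dba)3 (1.5 mol %), (S)-tBu-PHOX [(S)-4-tert-butyl-2-(2-diphenylphosphinophenyl)-4,5-dihydrooxazole] (6 mol %), iPr2NEt, THF, 70 °C
Reagents that add atoms: none
Why: Asymmetric Mizoroki–Heck arylation: after oxidative addition of the triflate to zerovalent palladium, the cationic aryl complex inserts the enol ether with the aryl group at C2 on the enantioface chosen by the ligand, and β-hydride elimination with prompt alkene release leaves the double bond at C3=C4, so the ligand sets the single stereocentre (R, the future C7).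

**Step 3**
Reactants: 5 (4-hydroxy-3,5-dimethoxyphenyl)acetic acid
Product: 7 [4-(TBSO)-3,5-dimethoxyphenyl]acetic acid, via bis-silylated ester 6 (not isolated)
Conditions: TBSCl (2.2 equiv), imidazole, DMF, rt; then AcOH–THF–H2O, rt
Reagents that add atoms: tert-butyldimethylsilyl chloride, CC(C)(C)[Si](C)(C)Cl
Why: Silyl ether formation on both acidic hydroxyls followed by selective hydrolysis of the labile silyl ester should leave the hindered aryl silyl ether in place; no stereocentre is involved.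

**Step 4**
Reactants: 7 [4-(TBSO)-3,5-dimethoxyphenyl]acetic acid
Product: 9 (±)-2-chloro-2-[4-(TBSO)-3,5-dimethoxyphenyl]acetic acid, via dilithium enediolate 8 (not isolated)
Conditions: LiN(iPr)2 (2.2 equiv), THF, −78 to 0 °C; then cannulated into C2Cl6, THF, −78 °C; cold dilute aqueous HCl work-up
Reagents that add atoms: hexachloroethane, ClC(Cl)(Cl)C(Cl)(Cl)Cl
Why: α-Halogenation of a carboxylic acid dianion: the enediolate takes positive chlorine from C2Cl6 (inverse addition limits proton exchange and over-chlorination), giving the racemic α-chloro acid whose stereocentre is erased in the next step.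

**Step 5**
Reactants: 9 (±)-2-chloro-2-[4-(TBSO)-3,5-dimethoxyphenyl]acetic acid; 4 (2R)-2-[4-(benzyloxy)-3-methoxyphenyl]-2,5-dihydrofuran
Product: 12 (1S,4R,5R)-4-[4-(benzyloxy)-3-methoxyphenyl]-7-chloro-7-[4-(TBSO)-3,5-dimethoxyphenyl]-3-oxabicyclo[3.2.0]heptan-6-one (either or both C7 epimers), via acid chloride 10 (not isolated), via aryl(chloro)ketene 11 (not isolated)
Conditions: 9 (2.5 equiv), (COCl)2, DMF (cat.), CH2Cl2, 0 °C to rt, then evaporation; slow addition to 4, Et3N, toluene, 70 °C
Reagents that add atoms: none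
Why: Dehydrochlorination gives the aryl(chloro)ketene, whose chlorine makes it electrophilic enough for a thermal ketene–alkene (2+2) cycloaddition (concerted, suprafacial on the alkene) with the unactivated cis-alkene; approach anti to the C7 aryl group sets C8 and C8′ (cis fusion, C7 aryl exo), the bulky Ar(Cl)C terminus should bond to C8′ (remote from the substituted C7) and the carbonyl carbon to C8, and the quaternary α-carbon cannot epimerise under the amine.

**Step 6**
Reactants: 12 (1S,4R,5R)-4-[4-(benzyloxy)-3-methoxyphenyl]-7-chloro-7-[4-(TBSO)-3,5-dimethoxyphenyl]-3-oxabicyclo[3.2.0]heptan-6-one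
Product: 13 (1S,4R,5R,7S)-4-[4-(benzyloxy)-3-methoxyphenyl]-7-[4-(TBSO)-3,5-dimethoxyphenyl]-3-oxabicyclo[3.2.0]heptan-6-one (4-aryl exo; 7-aryl endo)
Conditions: Bu3SnH, Et3B (cat.), air, toluene, −40 °C
Reagents that add atoms: none
Why: Radical dehalogenation of an α-chloro ketone: the stannyl radical abstracts chlorine from either epimer to give one planar benzylic α-keto radical, and hydrogen transfer from the bulky Bu3SnH on the open convex face should place H exo and the aryl group endo at C7′, under neutral conditions that cannot epimerise the product.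

**Step 7**
Reactants: 13 (1S,4R,5R,7S)-4-[4-(benzyloxy)-3-methoxyphenyl]-7-[4-(TBSO)-3,5-dimethoxyphenyl]-3-oxabicyclo[3.2.0]heptan-6-one
Product: 15 (3S,3aS,6R,6aR)-6-[4-(benzyloxy)-3-methoxyphenyl]-3-[4-(TBSO)-3,5-dimethoxyphenyl]tetrahydro-1H,3H-furo[3,4-c]furan-1-one, via Criegee adduct 14 (not isolated)
Conditions: mCPBA, NaHCO3, CH2Cl2, 0 °C
Reagents that add atoms: 3-chloroperbenzoic acid, OOC(=O)c1cccc(Cl)c1
Why: The peracid adds to the strained C9 carbonyl to give Criegee adduct 14, and the benzylic carbon C7′ then shifts from C9 to the proximal peroxide oxygen as 3-chlorobenzoate leaves, which forms the C7′–O bond. The closest known reaction type is the Baeyer–Villiger ring expansion of fused cyclobutanones to γ-lactones. The five-membered lactone ring is not closed by a cyclisation but arises by enlargement of the four-membered ring through this 1,2-shift. No new stereocentre is formed; C7′ keeps its endo aryl group because the migrating carbon moves with retention, and C7, C8 and C8′ are not involved. The step needs migration of C7′ in preference to C8, which should follow from the higher migratory aptitude of a secondary benzylic carbon over the ring-fusion carbon C8, itself deactivated by the β-oxygen on C7. It also needs the ketone to react before the electron-rich arenes and without acid-induced epimerisation, which the release of ring strain and the hydrogencarbonate buffer at 0 °C should ensure.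

**Step 8**
Reactants: 15 (3S,3aS,6R,6aR)-6-[4-(benzyloxy)-3-methoxyphenyl]-3-[4-(TBSO)-3,5-dimethoxyphenyl]tetrahydro-1H,3H-furo[3,4-c]furan-1-one
Product: 16 [(2R,3S,4S)-2-[4-(benzyloxy)-3-methoxyphenyl]-4-[(S)-[4-(TBSO)-3,5-dimethoxyphenyl](hydroxy)methyl]tetrahydrofuran-3-yl]methanol
Conditions: LiBH4, THF, 0 °C to rt
Reagents that add atoms: none
Why: Hydride reduction of a γ-lactone to the 1,4-diol with LiBH4 should leave all four stereocentres, the silyl ether and the benzyl ether untouched.

**Step 9**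
Reactants: 16 [(2R,3S,4S)-2-[4-(benzyloxy)-3-methoxyphenyl]-4-[(S)-[4-(TBSO)-3,5-dimethoxyphenyl](hydroxy)methyl]tetrahydrofuran-3-yl]methanol
Product: 18 (1S,3aS,4R,6aS)-4-[4-(benzyloxy)-3-methoxyphenyl]-1-[4-(TBSO)-3,5-dimethoxyphenyl]tetrahydro-1H,3H-furo[3,4-c]furan, via primary mesylate 17 (not isolated)
Conditions: MsCl (1.05 equiv), pyridine, CH2Cl2, −10 °C to rt
Reagents that add atoms: none
Why: Selective sulfonylation of the primary hydroxyl and intramolecular Williamson etherification (5-exo-tet SN2 at C9 by the benzylic C7′ hydroxyl) close the second tetrahydrofuran ring without breaking the C7′–O bond, so the endo aryl group is retained and no Lewis acid that could ionise the benzylic ethers is present.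

**Step 10**
Reactants: 18 (1S,3aS,4R,6aS)-4-[4-(benzyloxy)-3-methoxyphenyl]-1-[4-(TBSO)-3,5-dimethoxyphenyl]tetrahydro-1H,3H-furo[3,4-c]furan
Product: 19 4-[(1S,3aS,4R,6aS)-4-[4-(benzyloxy)-3-methoxyphenyl]tetrahydro-1H,3H-furo[3,4-c]furan-1-yl]-2,6-dimethoxyphenol
Conditions: Bu4NF, AcOH, THF, 0 °C
Reagents that add atoms: none
Why: Fluoride-mediated desilylation of the aryl silyl ether, buffered with acetic acid so that no free phenoxide para to the C7′ benzylic ether persists.

**Step 11**
Reactants: 20 (S)-4-benzyloxazolidin-2-one; 21 bromoacetyl bromide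
Product: 23 (S)-4-benzyl-3-(bromoacetyl)oxazolidin-2-one, via lithium oxazolidinide 22 (not isolated)
Conditions: n-BuLi, THF, −78 °C; then 21, −78 to 0 °C
Reagents that add atoms: none
Why: N-Acylation of the lithiated oxazolidinone with an acid bromide at low temperature is standard and does not touch the auxiliary stereocentre.

**Step 12**
Reactants: 19 4-[(1S,3aS,4R,6aS)-4-[4-(benzyloxy)-3-methoxyphenyl]tetrahydro-1H,3H-furo[3,4-c]furan-1-yl]-2,6-dimethoxyphenol; 23 (S)-4-benzyl-3-(bromoacetyl)oxazolidin-2-one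
Product: 24 (4S)-4-benzyl-3-[(ArO)acetyl]oxazolidin-2-one
Conditions: K2CO3, acetone, rt
Reagents that add atoms: none
Why: Williamson ether synthesis: the hindered 2,6-dimethoxyphenoxide displaces the activated primary α-bromo imide (SN2) under mild carbonate conditions at room temperature, which should not open the para-benzylic ether.

**Step 13**
Reactants: 24 (4S)-4-benzyl-3-[(ArO)acetyl]oxazolidin-2-one; 25 4-(benzyloxy)-3,5-dimethoxybenzaldehyde
Product: 27 (4S)-4-benzyl-3-[(2S,3R)-2-(ArO)-3-[4-(benzyloxy)-3,5-dimethoxyphenyl]-3-hydroxypropanoyl]oxazolidin-2-one, via boron enolate 26 (not isolated)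
Conditions: Bu2BOTf, iPr2NEt, CH2Cl2, −78 to 0 °C; then 25, −78 to 0 °C; pH 7 buffer, MeOH, H2O2, 0 °C
Reagents that add atoms: none
Why: Evans syn aldol reaction: the (Z)-dibutylboron enolate adds to the aldehyde through a closed Zimmerman–Traxler transition state on the enolate face away from the benzyl group of the (S)-auxiliary, setting C8″ and C7″ syn (threo, the future 7″R,8″R pair).

**Step 14**
Reactants: 27 (4S)-4-benzyl-3-[(2S,3R)-2-(ArO)-3-[4-(benzyloxy)-3,5-dimethoxyphenyl]-3-hydroxypropanoyl]oxazolidin-2-one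
Product: 28 (1R,2R)-2-(ArO)-1-[4-(benzyloxy)-3,5-dimethoxyphenyl]propane-1,3-diol
Conditions: LiBH4, H2O (1 equiv), THF, 0 °C
Reagents that add atoms: none
Why: Reductive cleavage of the N-acyl oxazolidinone with LiBH4 gives the primary alcohol C9″ and releases the auxiliary without touching the two new stereocentres.

**Step 15**
Reactants: 28 (1R,2R)-2-(ArO)-1-[4-(benzyloxy)-3,5-dimethoxyphenyl]propane-1,3-diol
Product: 29 (1R,2R)-1-(4-hydroxy-3,5-dimethoxyphenyl)-2-[4-[(1S,3aS,4R,6aS)-4-(4-hydroxy-3-methoxyphenyl)tetrahydro-1H,3H-furo[3,4-c]furan-1-yl]-2,6-dimethoxyphenoxy]propane-1,3-diol (CNP0317965.1)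
Conditions: H2 (1 atm), Pd/C (10 %), EtOAc, rt
Reagents that add atoms: none
Why: Catalytic hydrogenolysis of the two aryl benzyl ethers over Pd/C in neutral ethyl acetate, stopped after uptake of two equivalents of H2, should be much faster than cleavage of the benzylic C–O bonds of the furofuran and of the secondary benzylic alcohol.

**Compound list**

1 | 4-(benzyloxy)-3-methoxyphenol | COc1cc(O)ccc1OCc1ccccc1 | starting material
2 | 4-(benzyloxy)-3-methoxyphenyl trifluoromethanesulfonate | COc1cc(OS(=O)(=O)C(F)(F)F)ccc1OCc1ccccc1 | intermediate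
3 | 2,3-dihydrofuran | C1=COCC1 | starting material
4 | (2R)-2-[4-(benzyloxy)-3-methoxyphenyl]-2,5-dihydrofuran | COc1cc([C@@H]2OCC=C2)ccc1OCc1ccccc1 | intermediate
5 | (4-hydroxy-3,5-dimethoxyphenyl)acetic acid | COc1cc(CC(=O)O)cc(OC)c1O | starting material
6 | tert-butyldimethylsilyl [4-(tert-butyldimethylsilyloxy)-3,5-dimethoxyphenyl]acetate (not isolated) | COc1cc(CC(=O)O[Si](C)(C)C(C)(C)C)cc(OC)c1O[Si](C)(C)C(C)(C)C | intermediate
7 | [4-(tert-butyldimethylsilyloxy)-3,5-dimethoxyphenyl]acetic acid | COc1cc(CC(=O)O)cc(OC)c1O[Si](C)(C)C(C)(C)C | intermediate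
8 | dilithium enediolate of 7 (not isolated) | [Li+].[Li+].COc1cc(C=C([O-])[O-])cc(OC)c1O[Si](C)(C)C(C)(C)C | intermediate
9 | (±)-2-chloro-2-[4-(tert-butyldimethylsilyloxy)-3,5-dimethoxyphenyl]acetic acid | COc1cc(C(Cl)C(=O)O)cc(OC)c1O[Si](C)(C)C(C)(C)C | intermediate
10 | (±)-2-chloro-2-[4-(tert-butyldimethylsilyloxy)-3,5-dimethoxyphenyl]acetyl chloride (not isolated) | COc1cc(C(Cl)C(Cl)=O)cc(OC)c1O[Si](C)(C)C(C)(C)C | intermediate
11 | chloro[4-(tert-butyldimethylsilyloxy)-3,5-dimethoxyphenyl]ketene (not isolated) | COc1cc(C(Cl)=C=O)cc(OC)c1O[Si](C)(C)C(C)(C)C | intermediate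
12 | (1S,4R,5R)-4-[4-(benzyloxy)-3-methoxyphenyl]-7-chloro-7-[4-(tert-butyldimethylsilyloxy)-3,5-dimethoxyphenyl]-3-oxabicyclo[3.2.0]heptan-6-one; cis-fused, 4-aryl exo, C7 configuration open | COc1cc([C@@H]2OC[C@@H]3[C@H]2C(=O)C3(Cl)c2cc(OC)c(O[Si](C)(C)C(C)(C)C)c(OC)c2)ccc1OCc1ccccc1 | intermediate
13 | (1S,4R,5R,7S)-4-[4-(benzyloxy)-3-methoxyphenyl]-7-[4-(tert-butyldimethylsilyloxy)-3,5-dimethoxyphenyl]-3-oxabicyclo[3.2.0]heptan-6-one; 4-aryl exo, 7-aryl endo | COc1cc([C@@H]2OC[C@@H]3[C@H]2C(=O)[C@@H]3c2cc(OC)c(O[Si](C)(C)C(C)(C)C)c(OC)c2)ccc1OCc1ccccc1 | intermediate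
14 | Criegee adduct of 13: 6-hydroxy-6-(3-chlorobenzoylperoxy) derivative, C6 configuration open (not isolated) | COc1cc([C@@H]2OC[C@@H]3[C@H]2C(O)(OOC(=O)c2cccc(Cl)c2)[C@@H]3c2cc(OC)c(O[Si](C)(C)C(C)(C)C)c(OC)c2)ccc1OCc1ccccc1 | intermediate
15 | (3S,3aS,6R,6aR)-6-[4-(benzyloxy)-3-methoxyphenyl]-3-[4-(tert-butyldimethylsilyloxy)-3,5-dimethoxyphenyl]tetrahydro-1H,3H-furo[3,4-c]furan-1-one; 6-aryl exo, 3-aryl endo | COc1cc([C@@H]2OC[C@@H]3[C@H]2C(=O)O[C@@H]3c2cc(OC)c(O[Si](C)(C)C(C)(C)C)c(OC)c2)ccc1OCc1ccccc1 | intermediate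
16 | [(2R,3S,4S)-2-[4-(benzyloxy)-3-methoxyphenyl]-4-[(S)-[4-(tert-butyldimethylsilyloxy)-3,5-dimethoxyphenyl](hydroxy)methyl]tetrahydrofuran-3-yl]methanol | COc1cc([C@@H]2OC[C@@H]([C@H](O)c3cc(OC)c(O[Si](C)(C)C(C)(C)C)c(OC)c3)[C@H]2CO)ccc1OCc1ccccc1 | intermediate
17 | primary methanesulfonate of 16 (not isolated) | COc1cc([C@@H]2OC[C@@H]([C@H](O)c3cc(OC)c(O[Si](C)(C)C(C)(C)C)c(OC)c3)[C@H]2COS(C)(=O)=O)ccc1OCc1ccccc1 | intermediate
18 | (1S,3aS,4R,6aS)-4-[4-(benzyloxy)-3-methoxyphenyl]-1-[4-(tert-butyldimethylsilyloxy)-3,5-dimethoxyphenyl]tetrahydro-1H,3H-furo[3,4-c]furan; lignan descriptors 7R,8S,7′S,8′S | COc1cc([C@@H]2OC[C@@H]3[C@H]2CO[C@@H]3c2cc(OC)c(O[Si](C)(C)C(C)(C)C)c(OC)c2)ccc1OCc1ccccc1 | intermediate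
19 | 4-[(1S,3aS,4R,6aS)-4-[4-(benzyloxy)-3-methoxyphenyl]tetrahydro-1H,3H-furo[3,4-c]furan-1-yl]-2,6-dimethoxyphenol | COc1cc([C@@H]2OC[C@@H]3[C@H]2CO[C@@H]3c2cc(OC)c(O)c(OC)c2)ccc1OCc1ccccc1 | intermediate
20 | (S)-4-benzyloxazolidin-2-one | O=C1N[C@@H](Cc2ccccc2)CO1 | starting material
21 | bromoacetyl bromide | BrCC(Br)=O | starting material
22 | lithium salt of 20, N-lithiated (not isolated) | [Li+].O=C1[N-][C@@H](Cc2ccccc2)CO1 | intermediate
23 | (S)-4-benzyl-3-(bromoacetyl)oxazolidin-2-one | O=C1N(C(=O)CBr)[C@@H](Cc2ccccc2)CO1 | intermediate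
24 | (4S)-4-benzyl-3-[(ArO)acetyl]oxazolidin-2-one, ArO = aryloxy residue of 19 | COc1cc([C@@H]2OC[C@@H]3[C@H]2CO[C@@H]3c2cc(OC)c(OCC(=O)N4C(=O)OC[C@@H]4Cc4ccccc4)c(OC)c2)ccc1OCc1ccccc1 | intermediate
25 | 4-(benzyloxy)-3,5-dimethoxybenzaldehyde | COc1cc(C=O)cc(OC)c1OCc1ccccc1 | starting material
26 | (Z)-dibutylboron enolate of 24 (not isolated) | COc1cc([C@@H]2OC[C@@H]3[C@H]2CO[C@@H]3c2cc(OC)c(O/C=C(\OB(CCCC)CCCC)N4C(=O)OC[C@@H]4Cc4ccccc4)c(OC)c2)ccc1OCc1ccccc1 | intermediate
27 | (4S)-4-benzyl-3-[(2S,3R)-2-(ArO)-3-[4-(benzyloxy)-3,5-dimethoxyphenyl]-3-hydroxypropanoyl]oxazolidin-2-one | COc1cc([C@@H]2OC[C@@H]3[C@H]2CO[C@@H]3c2cc(OC)c(O[C@H](C(=O)N4C(=O)OC[C@@H]4Cc4ccccc4)[C@H](O)c4cc(OC)c(OCc5ccccc5)c(OC)c4)c(OC)c2)ccc1OCc1ccccc1 | intermediate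
28 | (1R,2R)-2-(ArO)-1-[4-(benzyloxy)-3,5-dimethoxyphenyl]propane-1,3-diol | COc1cc([C@@H]2OC[C@@H]3[C@H]2CO[C@@H]3c2cc(OC)c(O[C@H](CO)[C@H](O)c4cc(OC)c(OCc5ccccc5)c(OC)c4)c(OC)c2)ccc1OCc1ccccc1 | intermediate
29 | (1R,2R)-1-(4-hydroxy-3,5-dimethoxyphenyl)-2-[4-[(1S,3aS,4R,6aS)-4-(4-hydroxy-3-methoxyphenyl)tetrahydro-1H,3H-furo[3,4-c]furan-1-yl]-2,6-dimethoxyphenoxy]propane-1,3-diol | COc1cc([C@@H]2OC[C@@H]3[C@H]2CO[C@@H]3c2cc(OC)c(O[C@H](CO)[C@H](O)c3cc(OC)c(O)c(OC)c3)c(OC)c2)ccc1O | target

**Step count and risks**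

Total step count: 15. Longest linear sequence: 12 steps (steps 3–10 and 12–15 from acid 5; equally steps 1, 2, 5–10 and 12–15 from phenol 1).

Steps most likely to fail:

Step 5. Amine-induced oligomerisation of ketene 11 may outrun cycloaddition to the inductively deactivated cis-alkene of 4, and part of the ketene may add in the reversed orientation (carbonyl carbon to C8′), since only steric bias separates the two alkene carbons. The fallback sets out from acid 7 and dihydrofuran 4 and returns at ketone 13. Acid 7 is coupled with dimethylamine (carbodiimide, CH2Cl2) to N,N-dimethyl-2-[4-(tert-butyldimethylsilyloxy)-3,5-dimethoxyphenyl]acetamide F1. Tf2O and 2,4,6-collidine in 1,2-dichloroethane convert it into the keteniminium triflate F2, a much stronger electrophile that is known to add to unactivated cis-alkenes. Heating with 4 should give the cyclobutaniminium triflate F3, and hydrolysis with aqueous NaHCO3 the ketone, expected as the more stable exo-aryl epimer F4. Deprotonation at the benzylic carbon with LiN(SiMe3)2 in THF at −78 °C gives the lithium enolate F5, and protonation at −78 °C with 2,6-di-tert-butylphenol on the convex face should give endo ketone 13.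

Step 6. Hydrogen transfer may reach both faces of the planar benzylic radical and erode the endo preference at C7′. The fallback sets out from chloro ketone 12 and returns at 13, and sets the stereocentre by protonating an enolate with a proton donor whose size can be chosen. Zinc dust and Me3SiCl in THF reduce the α-chloro ketone and trap the enolate as the trimethylsilyl enol ether F6. MeLi in THF at −20 °C releases the lithium enolate F7, which is protonated at −78 °C with 2,6-di-tert-butylphenol from the convex face.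

Step 9. The electron-rich benzylic C7′ hydroxyl may be sulfonylated or ionised in competition with the primary hydroxyl, so that the ring closes through a benzylic cation and the endo configuration is lost. The fallback sets out from lactone 15 and returns at furofuran 18 without any cation at C7′ or C9. Reduction with iBu2AlH in CH2Cl2 at −78 °C gives the lactol F8, and 1,1′-thiocarbonyldiimidazole converts it into the imidazolyl thionocarbonate F9. Bu3SnH and AIBN in toluene at 80 °C (Barton–McCombie deoxygenation through the α-alkoxy radical at C9) should then give 18.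

**Further compounds**

F1 | step 5 | N,N-dimethyl-2-[4-(tert-butyldimethylsilyloxy)-3,5-dimethoxyphenyl]acetamide | COc1cc(CC(=O)N(C)C)cc(OC)c1O[Si](C)(C)C(C)(C)C
F2 | step 5 | N,N-dimethyl keteniminium triflate from F1 | COc1cc(C=C=[N+](C)C)cc(OC)c1O[Si](C)(C)C(C)(C)C.[O-]S(=O)(=O)C(F)(F)F
F3 | step 5 | cyclobutaniminium triflate (N,N-dimethyliminium of the cyclobutanone, C7 configuration open) | COc1cc([C@@H]2OC[C@@H]3[C@H]2C(=[N+](C)C)C3c2cc(OC)c(O[Si](C)(C)C(C)(C)C)c(OC)c2)ccc1OCc1ccccc1.[O-]S(=O)(=O)C(F)(F)F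
F4 | step 5 | (1S,4R,5R,7R)-4-[4-(benzyloxy)-3-methoxyphenyl]-7-[4-(tert-butyldimethylsilyloxy)-3,5-dimethoxyphenyl]-3-oxabicyclo[3.2.0]heptan-6-one (exo-aryl epimer of 13) | COc1cc([C@@H]2OC[C@@H]3[C@H]2C(=O)[C@H]3c2cc(OC)c(O[Si](C)(C)C(C)(C)C)c(OC)c2)ccc1OCc1ccccc1
F5 | step 5 | lithium enolate of F4 (C6–C7 enolate) | [Li+].COc1cc([C@@H]2OC[C@@H]3[C@H]2C([O-])=C3c2cc(OC)c(O[Si](C)(C)C(C)(C)C)c(OC)c2)ccc1OCc1ccccc1
F6 | step 6 | trimethylsilyl enol ether (6-trimethylsilyloxy-6-ene) derived from 12 | COc1cc([C@@H]2OC[C@@H]3[C@H]2C(O[Si](C)(C)C)=C3c2cc(OC)c(O[Si](C)(C)C(C)(C)C)c(OC)c2)ccc1OCc1ccccc1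
F7 | step 6 | lithium enolate from F6 (same structure as F5) | [Li+].COc1cc([C@@H]2OC[C@@H]3[C@H]2C([O-])=C3c2cc(OC)c(O[Si](C)(C)C(C)(C)C)c(OC)c2)ccc1OCc1ccccc1
F8 | step 9 | lactol of 15 (1-hydroxy compound, anomer mixture) | COc1cc([C@@H]2OC[C@@H]3[C@H]2C(O)O[C@@H]3c2cc(OC)c(O[Si](C)(C)C(C)(C)C)c(OC)c2)ccc1OCc1ccccc1
F9 | step 9 | O-lactol 1H-imidazole-1-carbothioate of F8 | COc1cc([C@@H]2OC[C@@H]3[C@H]2C(OC(=S)n2ccnc2)O[C@@H]3c2cc(OC)c(O[Si](C)(C)C(C)(C)C)c(OC)c2)ccc1OCc1ccccc1
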